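**Strategy.** The tetralin is cut into a diarylmethyl unit and the five carbons of dimethyl itaconate. The key step is a formal (3+3) annulation run in one flask: fluoride unmasks a para-quinone methide whose exocyclic carbon C1 (the diarylmethine) accepts the itaconate dienolate enantioselectively (C1–C2), then the phenoxide of fused ring A closes through its para carbon C4a onto the acrylate CH2, the benzylic C4 (C4–C4a). It exploits both phenols: the 4-OH of the pendant ring lies para to C1, the 7-OH of ring A lies para to C4a. The precursor is a bis-silylated diarylmethyl acetate; ester equilibration gives the all-trans array and LiAlH4 completes the diol.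

Key step: step 3

Remark on numbering: tetralin numbering is used throughout. C1 carries the pendant aryl, C2 and C3 carry the one-carbon side chains, C4 is the benzylic CH2, C4a and C8a are the ring-fusion carbons, and ring A is the fused arene.

Assumption: the sense of induction of the cinchonidinium salt in step 3 cannot be predicted with certainty; if it proves opposite, the pseudoenantiomeric N-(9-anthracenylmethyl)cinchoninium chloride is used instead.

Step 1
Reactants: 1 4-bromo-2,6-dimethoxyphenol
Product: 2 (4-bromo-2,6-dimethoxyphenoxy)(tert-butyl)dimethylsilane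
Conditions: TBSCl, imidazole, DMF, rt
Reagents that add atoms: tert-butyldimethylsilyl chloride (TBSCl), CC(C)(C)[Si](C)(C)Cl
Why: Imidazole-promoted O-silylation (silyl ether protection) should proceed cleanly on the hindered phenol and masks the acidic OH for the halogen–lithium exchange; no stereocenter is formed.

Step 2
Reactants: 2 (4-bromo-2,6-dimethoxyphenoxy)(tert-butyl)dimethylsilane, 3 3-[(tert-butyldimethylsilyl)oxy]-4-methoxybenzaldehyde
Product: 6 racemic [3-(tert-butyldimethylsilyloxy)-4-methoxyphenyl][4-(tert-butyldimethylsilyloxy)-3,5-dimethoxyphenyl]methyl acetate, via aryllithium 4 (not isolated), via lithium diarylmethanolate 5 (not isolated)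
Conditions: n-BuLi, THF, −78 °C; then 3; then Ac2O, −78 °C to 0 °C
Reagents that add atoms: acetic anhydride (Ac2O), CC(=O)OC(C)=O
Why: Bromine–lithium exchange, 1,2-addition of the aryllithium to the aldehyde and O-acetylation of the resulting alkoxide in the same flask should give the diarylmethyl acetate, whose carbinol stereocenter forms as the racemate and is of no consequence because this carbon becomes trigonal in 8.

Step 3
Reactants: 6 racemic [3-(tert-butyldimethylsilyloxy)-4-methoxyphenyl][4-(tert-butyldimethylsilyloxy)-3,5-dimethoxyphenyl]methyl acetate, 7 dimethyl itaconate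
Product: 11 dimethyl (1R,2S,3S)-7-hydroxy-1-(4-hydroxy-3,5-dimethoxyphenyl)-6-methoxy-1,2,3,4-tetrahydronaphthalene-2,3-dicarboxylate, via quinone methide 8 (not isolated), via 1,6-adduct 9 (not isolated), via tetralin diester epimer mixture 10 (not isolated)
Conditions: CsF, N-(9-anthracenylmethyl)cinchonidinium chloride (10 mol %), toluene, −20 °C; then NaOMe, MeOH, 60 °C; then aq. HCl
Reagents that add atoms: none
Why: Proposed new method: fluoride cleaves both silyl ethers, the 4-phenoxide of the pendant ring expels acetate (1,6-elimination) to give quinone methide 8, the chiral ammonium dienolate of 7 adds through its alpha carbon to the exocyclic carbon of 8 (1,6-conjugate addition, C1–C2) to give 9, and under NaOMe the 3-phenoxide of ring A attacks the acrylate CH2 of 9 through its para carbon (C4–C4a) and re-aromatises by tautomerisation. The closest known reaction types are the phase-transfer-catalysed asymmetric 1,6-addition of malonate enolates to para-quinone methides and the base-mediated para-C-Michael addition of phenoxides to acrylates (as in the addition of 2,6-di-tert-butylphenol to methyl acrylate); their union as a formal (3+3) annulation with an itaconate is new. The cyclohexane ring closes in a 6-endo-trig Michael mode onto C4. C1 is set in the intermolecular addition by the ion pair of the cinchonidinium cation with the dienolate (S in 9, which becomes R in 11 only through a change of CIP priorities), and C2 and C3, both alpha to esters, equilibrate under NaOMe to the all-trans, all-pseudoequatorial diester 11 while C1, lacking an acidic hydrogen, is retained. The step needs alpha rather than gamma attack of the dienolate, which the higher charge density at the ester-bearing carbon should favour as in Stobbe-type condensations of itaconates, and closure on ring A para to its phenoxide, which is secured because the pendant phenoxide activates only its substituted ortho carbons and its ipso carbon (a reversible 5-endo-trig spiro closure) and because the ortho site of ring A is flanked on both sides. Isomerisation of 9 to the methylmaleate and methoxide addition to its acrylate are reversible under the same base and should drain through the irreversible aromatic ring closure.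

Step 4
Reactants: 11 dimethyl (1R,2S,3S)-7-hydroxy-1-(4-hydroxy-3,5-dimethoxyphenyl)-6-methoxy-1,2,3,4-tetrahydronaphthalene-2,3-dicarboxylate
Product: 12 [(1R,2S,3S)-7-hydroxy-1-(4-hydroxy-3,5-dimethoxyphenyl)-6-methoxy-1,2,3,4-tetrahydronaphthalene-2,3-diyl]dimethanol (CID70697973)
Conditions: LiAlH4, THF, 0 °C to reflux; then aq. HCl
Reagents that add atoms: none
Why: LiAlH4 reduction of both esters to primary alcohols (ester reduction, after two hydrides are spent on the phenols) should give the diol without touching C1, C2 or C3, which already hold the thermodynamic all-trans arrangement so that the basic hydride cannot scramble them before reduction.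

**Compound list**

1 | 4-bromo-2,6-dimethoxyphenol | COc1cc(Br)cc(OC)c1O | starting material
2 | (4-bromo-2,6-dimethoxyphenoxy)(tert-butyl)dimethylsilane | COc1cc(Br)cc(OC)c1O[Si](C)(C)C(C)(C)C | intermediate
3 | 3-[(tert-butyldimethylsilyl)oxy]-4-methoxybenzaldehyde | COc1ccc(C=O)cc1O[Si](C)(C)C(C)(C)C | starting material
4 | [4-(tert-butyldimethylsilyloxy)-3,5-dimethoxyphenyl]lithium | [Li]c1cc(OC)c(O[Si](C)(C)C(C)(C)C)c(OC)c1 | intermediate
5 | lithium [3-(tert-butyldimethylsilyloxy)-4-methoxyphenyl][4-(tert-butyldimethylsilyloxy)-3,5-dimethoxyphenyl]methanolate (racemic) | [Li]OC(c1ccc(OC)c(O[Si](C)(C)C(C)(C)C)c1)c1cc(OC)c(O[Si](C)(C)C(C)(C)C)c(OC)c1 | intermediate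
6 | [3-(tert-butyldimethylsilyloxy)-4-methoxyphenyl][4-(tert-butyldimethylsilyloxy)-3,5-dimethoxyphenyl]methyl acetate (racemic) | CC(=O)OC(c1ccc(OC)c(O[Si](C)(C)C(C)(C)C)c1)c1cc(OC)c(O[Si](C)(C)C(C)(C)C)c(OC)c1 | intermediate
7 | dimethyl itaconate (dimethyl 2-methylidenebutanedioate) | COC(=O)CC(=C)C(=O)OC | starting material
8 | 4-[(3-hydroxy-4-methoxyphenyl)methylidene]-2,6-dimethoxycyclohexa-2,5-dien-1-one | COC1=CC(=Cc2ccc(OC)c(O)c2)C=C(OC)C1=O | intermediate
9 | dimethyl 2-[(S)-(3-hydroxy-4-methoxyphenyl)(4-hydroxy-3,5-dimethoxyphenyl)methyl]-3-methylidenebutanedioate (mixture at C2) | COc1ccc(cc1O)[C@@H](c1cc(OC)c(O)c(OC)c1)C(C(=O)OC)C(=C)C(=O)OC | intermediate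
10 | dimethyl (1R)-7-hydroxy-1-(4-hydroxy-3,5-dimethoxyphenyl)-6-methoxy-1,2,3,4-tetrahydronaphthalene-2,3-dicarboxylate (mixture of C2 and C3 epimers) | COc1cc2c(cc1O)[C@@H](c1cc(OC)c(O)c(OC)c1)C(C(=O)OC)C(C(=O)OC)C2 | intermediate
11 | dimethyl (1R,2S,3S)-7-hydroxy-1-(4-hydroxy-3,5-dimethoxyphenyl)-6-methoxy-1,2,3,4-tetrahydronaphthalene-2,3-dicarboxylate | COc1cc2c(cc1O)[C@@H](c1cc(OC)c(O)c(OC)c1)[C@H](C(=O)OC)[C@@H](C(=O)OC)C2 | intermediate
12 | [(1R,2S,3S)-7-hydroxy-1-(4-hydroxy-3,5-dimethoxyphenyl)-6-methoxy-1,2,3,4-tetrahydronaphthalene-2,3-diyl]dimethanol | COc1cc2c(cc1O)[C@@H](c1cc(OC)c(O)c(OC)c1)[C@H](CO)[C@@H](CO)C2 | target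

**Step count and risks**

Total step count: 4. Longest linear sequence: 4 steps (1 → 2 → 6 → 11 → 12).

Steps most likely to fail:

Step 3. The phenoxide ring closure may stall while the acrylate of 9 isomerises to the methylmaleate, closure may occur ortho to the phenoxide, the dienolate may attack through its gamma carbon, or the ion pair may give poor facial selectivity at C1. The fallback makes the C4–C4a bond by an aryl radical and uses known chemistry only. It sets out from compound 2, which is lithiated as in step 2 and added to 2-bromo-5-[(tert-butyldimethylsilyl)oxy]-4-methoxybenzaldehyde F1 (from commercial 2-bromo-5-hydroxy-4-methoxybenzaldehyde with TBSCl and imidazole in DMF). The resulting lithium bromodiarylmethanolate F2 is trapped with Ac2O as the bromo diarylmethyl acetate F3. CsF, the same ammonium salt and 7 in toluene at −20 °C, with an acidic quench, should give through the bromo quinone methide F4 the isolated bromo 1,6-adduct F5, which is the phase-transfer 1,6-addition alone. Bu3SnH and azobisisobutyronitrile in benzene at 80 °C should then close the ring by 6-endo-trig addition of the aryl radical to the acrylate CH2, giving the epimer mixture 10, and NaOMe in MeOH equilibrates it to 11, where the route is rejoined.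

Step 2. The electron-rich diarylmethyl acetate may ionise or hydrolyse during work-up and chromatography. The fallback sets out from the lithium alkoxide 5, which is quenched with water to the diarylmethanol F6. 4-Methylbenzenesulfinic acid in CH2Cl2 at rt replaces the hydroxyl by acid-promoted SN1 substitution and should give the stable diarylmethyl sulfone F7. Under the conditions of step 3, F7 loses sulfinate instead of acetate after desilylation and rejoins the route at quinone methide 8.

Step 4. Reduction may stop short on the poorly soluble aluminium phenoxides, and the polar tetrol may be lost on aluminium salts during work-up. The fallback sets out from 11: LiOH in THF/H2O hydrolyses both esters to the diacid F8, whose configuration is already the thermodynamic one, and BH3·SMe2 in THF followed by MeOH reduces the acids to the diol, rejoining the route at 12.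

**Further compounds**

F1 | step 3 | 2-bromo-5-[(tert-butyldimethylsilyl)oxy]-4-methoxybenzaldehyde | COc1cc(Br)c(C=O)cc1O[Si](C)(C)C(C)(C)C
F2 | step 3 | lithium [2-bromo-5-(tert-butyldimethylsilyloxy)-4-methoxyphenyl][4-(tert-butyldimethylsilyloxy)-3,5-dimethoxyphenyl]methanolate (racemic) | [Li]OC(c1cc(O[Si](C)(C)C(C)(C)C)c(OC)cc1Br)c1cc(OC)c(O[Si](C)(C)C(C)(C)C)c(OC)c1
F3 | step 3 | [2-bromo-5-(tert-butyldimethylsilyloxy)-4-methoxyphenyl][4-(tert-butyldimethylsilyloxy)-3,5-dimethoxyphenyl]methyl acetate (racemic) | CC(=O)OC(c1cc(O[Si](C)(C)C(C)(C)C)c(OC)cc1Br)c1cc(OC)c(O[Si](C)(C)C(C)(C)C)c(OC)c1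
F4 | step 3 | 4-[(2-bromo-5-hydroxy-4-methoxyphenyl)methylidene]-2,6-dimethoxycyclohexa-2,5-dien-1-one | COC1=CC(=Cc2cc(O)c(OC)cc2Br)C=C(OC)C1=O
F5 | step 3 | dimethyl 2-[(2-bromo-5-hydroxy-4-methoxyphenyl)(4-hydroxy-3,5-dimethoxyphenyl)methyl]-3-methylidenebutanedioate (diarylmethine configured as in 9, mixture at C2) | COc1cc(Br)c(cc1O)[C@@H](c1cc(OC)c(O)c(OC)c1)C(C(=O)OC)C(=C)C(=O)OC
F6 | step 2 | [3-(tert-butyldimethylsilyloxy)-4-methoxyphenyl][4-(tert-butyldimethylsilyloxy)-3,5-dimethoxyphenyl]methanol (racemic) | OC(c1ccc(OC)c(O[Si](C)(C)C(C)(C)C)c1)c1cc(OC)c(O[Si](C)(C)C(C)(C)C)c(OC)c1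
F7 | step 2 | tert-butyl{4-[[3-(tert-butyldimethylsilyloxy)-4-methoxyphenyl](4-methylbenzenesulfonyl)methyl]-2,6-dimethoxyphenoxy}dimethylsilane (racemic) | Cc1ccc(cc1)S(=O)(=O)C(c1ccc(OC)c(O[Si](C)(C)C(C)(C)C)c1)c1cc(OC)c(O[Si](C)(C)C(C)(C)C)c(OC)c1
F8 | step 4 | (1R,2S,3S)-7-hydroxy-1-(4-hydroxy-3,5-dimethoxyphenyl)-6-methoxy-1,2,3,4-tetrahydronaphthalene-2,3-dicarboxylic acid | COc1cc2c(cc1O)[C@@H](c1cc(OC)c(O)c(OC)c1)[C@H](C(=O)O)[C@@H](C(=O)O)C2
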